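Monday's run, with 200 µM of free catalyst, ended at 92.2% target and 4.4% uncatalysed product, and Wednesday's, with 50 µM, ended at 75.5% and 13.5%. You want the closing books of a flask between them, so keep a ledger of substrate, the limiting reagent, whose charge is smaller than the partner's.

| flask | substrate | partner | free catalyst | second catalyst | remark | time |
|---|---|---|---|---|---|---|
| Wednesday's | 5.0 × 10⁻⁴ M | 0.65 mM | 50 µM | 5 µM | run made earlier |  |
| Monday's | 5.0 × 10⁻⁴ M | 0.65 mM | 200 µM | 5 µM | run made earlier |  |
| flask | 5.0 × 10⁻⁴ M | 0.650 mM | 100 µM | 5.0 µM |  | 5.0 h |

| run | time / h | target / % | uncatalysed product / % |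
|---|---|---|---|
| Wednesday's | 0.250 | 65.2 | 12.3 |
| Wednesday's | 0.833 | 75.0 | 13.3 |
| Wednesday's | 1.33 | 75.2 | 12.9 |
| Wednesday's | 2.00 | 75.0 | 12.5 |
| Wednesday's | 3.00 | 75.5 | 13.5 |
| Monday's | 0.250 | 79.8 | 4.3 |
| Monday's | 0.417 | 85.4 | 4.0 |
| Monday's | 0.833 | 90.0 | 4.1 |
| Monday's | 1.50 | 92.0 | 4.2 |
| Monday's | 3.00 | 92.2 | 4.4 |

(standard deviation of a reading: 0.3 percentage points)

The first entry is the split between target and uncatalysed product. Multiply the free catalyst by the last reading of uncatalysed product over target: Wednesday's run gives 8.94 µM and Monday's 9.54 µM, close together although the catalyst charges differ. Their mean, 9.24 µM, is the split level, the free catalyst concentration that these plateaus read as equal shares of target and uncatalysed product. In the flask, with 100 µM, target over uncatalysed product is then 10.8.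

The second entry is the substrate that neither reading shows. Taken over uncatalysed product, it averages 0.794 in the two runs. So your books of the flask close at 7.93% uncatalysed product, 85.6% target and 6.30% unseen.

1. ratio of target to uncatalysed product at 2.5 s
2. ratio of target to uncatalysed product at 3.0 min
3. ratio of target to uncatalysed product at 5.0 h

- the earlier runs were read with a standard deviation of 0.3 percentage points

The forecast gave 4, 6.5 and 11.2 at the three times, its last value a little above your 10.8, and held that “Early ratios are therefore below the plateau”.

The flask gives 0.587, 6.96 and 11.2, so the forecast's earliest value is too high by a factor of 6.81, and the 10.8 from the split level lies a little below the flask's last value.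

    substrate + free catalyst → free catalyst + intermediate (k = 1200 M⁻¹ s⁻¹)
    partner + second catalyst + intermediate → second catalyst + target (k = 1.60 × 10⁷ M⁻² s⁻¹)
    substrate + partner → uncatalysed product (k = 18.0 M⁻¹ s⁻¹)
    2 substrate → self-condensation product (k = 19.0 M⁻¹ s⁻¹)
    2 second catalyst ⇌ resting dimer (K = 2.50 × 10⁷ M⁻¹, k = 9500 M⁻¹ s⁻¹)

At the start of the flask, substrate goes to intermediate 10 times as fast as to uncatalysed product, yet after 0.00141 h intermediate is made 4.55 times as fast as it is used up. Now take the neighbour charged with 8.5 × 10⁻⁶ M of second catalyst, all else as in the flask. Its free catalyst is unchanged, so the split level again gives 10.8. The neighbour stands at 0.896 after 2.5 s, against 0.587 in the flask, and at 11.4 after 5.0 h.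

The runs stem from a simulated flask with constants of no real substance, and the scatter is random.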